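**Retrosynthetic overview**
1. Stevensine 12 ⇒ open-chain 2-aminoimidazol-4-yl ketone 10 (carried as its Boc form 9). This breaks the C3a–C4 bond and the C4=C5 alkene, made by acid cyclodehydration onto pyrrole C3, so the azepinone closes last.
2. 9 ⇒ N-aroyl-2,3-dihydro-4-pyridone 6 + Boc-guanidine + "Br+". The guanidine is annulated across C5=C6 and the N1–C6 bond is cleaved.
3. 6 ⇒ 4-methoxypyridine 3 + acid chloride 2 + hydride, by dearomative reduction at C2. The pyridine ring supplies N7, C6, C5, C4 and imidazole C4'/C5' of the target.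
4. Ring order: pyrrole (bought) → temporary dihydropyridone → imidazole (six-membered ring opened) → azepinone.

Assumption 1: stevensine has no stereocentre and no stereogenic double bond, so it is achiral and no enantiomer has to be controlled.
Assumption 2: the Boc group of 9 is drawn on ring N1, as is usual for Boc-guanidine/α-halocarbonyl condensations. An exocyclic N-Boc isomer would behave the same way in step 4.

**Step 1**
Reactants: 1 4,5-dibromo-1H-pyrrole-2-carboxylic acid
Product: 2 4,5-dibromo-1H-pyrrole-2-carbonyl chloride (crude, used directly)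
Conditions: (COCl)2 (1.3 equiv), cat. DMF, CH2Cl2, 0 °C → rt; evaporate
Reagents that add atoms: oxalyl chloride, O=C(Cl)C(=O)Cl
Why: Vilsmeier-type acid chloride formation, in which the electron-poor dibromopyrrole ring and its N–H are inert to oxalyl chloride; no stereocentre is formed.

**Step 2 (key step)**
Reactants: 2 4,5-dibromo-1H-pyrrole-2-carbonyl chloride; 3 4-methoxypyridine
Product: 6 1-(4,5-dibromo-1H-pyrrole-2-carbonyl)-2,3-dihydropyridin-4(1H)-one, via 1-(4,5-dibromo-1H-pyrrole-2-carbonyl)-4-methoxypyridinium chloride 4 (not isolated), via (4,5-dibromo-1H-pyrrol-2-yl)(4-methoxy-1,2-dihydropyridin-1-yl)methanone 5 (not isolated)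
Conditions: 3 (1.5 equiv), NaBH4 (1.5 equiv), THF–MeOH, −78 °C, slow addition of 2 in THF; then 1 M aq HCl, 0 °C → rt
Reagents that add atoms: water, O
Why: N-acylation makes the pyridine ring electrophilic, the 4-OMe group blocks C4 so borohydride adds only at C2 (Fowler/Comins-type dearomative reduction of an N-acylpyridinium salt), and acid hydrolysis of the enol ether 5 gives the vinylogous imide 6 with the activating acyl group kept as part of the target; no stereocentre is formed.

**Step 3**
Reactants: 6 1-(4,5-dibromo-1H-pyrrole-2-carbonyl)-2,3-dihydropyridin-4(1H)-one; 7 N-Boc-guanidine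
Product: 9 tert-butyl 2-amino-4-{3-[(4,5-dibromo-1H-pyrrole-2-carbonyl)amino]propanoyl}-1H-imidazole-1-carboxylate, via 5-bromo-1-(4,5-dibromo-1H-pyrrole-2-carbonyl)-2,3-dihydropyridin-4(1H)-one 8 (not isolated)
Conditions: NBS (1.0 equiv), DMF, 0 °C, 30 min; then 7 (2.5 equiv), NaHCO3 (2 equiv), 0 → 40 °C
Reagents that add atoms: N-bromosuccinimide, O=C1CCC(=O)N1Br (its Br is carried only in 8 and leaves again as bromide)
Why: Proposed new method: NBS brominates the nucleophilic enaminone carbon C5 (known C5-halogenation of N-acyl-2,3-dihydro-4-pyridones), Boc-guanidine adds to the vinylogous-imide carbon C6 (aza-Michael), its second nitrogen displaces the now α-keto bromide, and E1cB expulsion of the amide nitrogen from C6 opens the six-membered ring and aromatises the 2-aminoimidazole, the closest known reaction types being the 3-halochromone/amidine domino synthesis of 4-acylimidazoles, the 2-bromo-3-alkoxyacrolein/amidine imidazole synthesis and the bromine-mediated addition of protected guanidine to N-acyl-1,2-dihydropyridines; no stereocentre survives.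

**Step 4**
Reactants: 9 tert-butyl 2-amino-4-{3-[(4,5-dibromo-1H-pyrrole-2-carbonyl)amino]propanoyl}-1H-imidazole-1-carboxylate
Product: 12 stevensine, via N-[3-(2-amino-1H-imidazol-4-yl)-3-oxopropyl]-4,5-dibromo-1H-pyrrole-2-carboxamide 10 (not isolated), via (±)-4-(2-amino-1H-imidazol-4-yl)-2,3-dibromo-4-hydroxy-4,5,6,7-tetrahydropyrrolo[2,3-c]azepin-8(1H)-one 11 (not isolated)
Conditions: neat MeSO3H, rt, 1 h, then 70 °C, sealed tube, 16 h; ice, aq NH3 to pH 9
Reagents that add atoms: none
Why: The acid removes the Boc group, N-protonation of the aminoimidazole turns the ketone of 10 into a dicationic (superelectrophilic) carbonyl that the only free pyrrole carbon C3 attacks in an intramolecular Friedel–Crafts hydroxyalkylation (the same seven-ring closure mode as aldisine-type cyclisations), and E1 dehydration of the doubly heteroaryl-stabilised carbinol 11 can only give the C4=C5 alkene, so the transient stereocentre of 11 is erased.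

**Compound list**
1 | 4,5-dibromo-1H-pyrrole-2-carboxylic acid | OC(=O)c1cc(Br)c(Br)[nH]1 | starting material
2 | 4,5-dibromo-1H-pyrrole-2-carbonyl chloride | ClC(=O)c1cc(Br)c(Br)[nH]1 | intermediate
3 | 4-methoxypyridine | COc1ccncc1 | starting material
4 | 1-(4,5-dibromo-1H-pyrrole-2-carbonyl)-4-methoxypyridinium chloride | COc1cc[n+](cc1)C(=O)c1cc(Br)c(Br)[nH]1.[Cl-] | intermediate (not isolated)
5 | (4,5-dibromo-1H-pyrrol-2-yl)(4-methoxy-1,2-dihydropyridin-1-yl)methanone | COC1=CCN(C=C1)C(=O)c1cc(Br)c(Br)[nH]1 | intermediate (not isolated)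
6 | 1-(4,5-dibromo-1H-pyrrole-2-carbonyl)-2,3-dihydropyridin-4(1H)-one | O=C1CCN(C=C1)C(=O)c1cc(Br)c(Br)[nH]1 | intermediate
7 | N-Boc-guanidine | CC(C)(C)OC(=O)NC(N)=N | starting material
8 | 5-bromo-1-(4,5-dibromo-1H-pyrrole-2-carbonyl)-2,3-dihydropyridin-4(1H)-one | O=C1CCN(C=C1Br)C(=O)c1cc(Br)c(Br)[nH]1 | intermediate (not isolated)
9 | tert-butyl 2-amino-4-{3-[(4,5-dibromo-1H-pyrrole-2-carbonyl)amino]propanoyl}-1H-imidazole-1-carboxylate | CC(C)(C)OC(=O)n1cc(nc1N)C(=O)CCNC(=O)c1cc(Br)c(Br)[nH]1 | intermediate
10 | N-[3-(2-amino-1H-imidazol-4-yl)-3-oxopropyl]-4,5-dibromo-1H-pyrrole-2-carboxamide (mesylate salt in the flask) | Nc1nc(c[nH]1)C(=O)CCNC(=O)c1cc(Br)c(Br)[nH]1 | intermediate (not isolated)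
11 | (±)-4-(2-amino-1H-imidazol-4-yl)-2,3-dibromo-4-hydroxy-4,5,6,7-tetrahydropyrrolo[2,3-c]azepin-8(1H)-one (racemic, transient) | Nc1nc(c[nH]1)C1(O)CCNC(=O)c2[nH]c(Br)c(Br)c12 | intermediate (not isolated)
12 | stevensine, 4-(2-amino-1H-imidazol-4-yl)-2,3-dibromo-6,7-dihydropyrrolo[2,3-c]azepin-8(1H)-one (achiral) | Nc1ncc(C2=CCNC(=O)c3[nH]c(Br)c(Br)c32)[nH]1 | target

**Total step count:** 4. **Longest linear sequence:** 4 (1 → 2 → 6 → 9 → 12).

**Steps most likely to fail, with fallbacks**

Step 4 carries the highest risk.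
- The ketone is a vinylogous-urea carbonyl and the pyrrole is deactivated.
- Retro-aza-Michael loss of the amide, reversible 1,3-oxazine formation and bromine scrambling can all compete.
- The fallback sets out from 9 and comes back at 12. It replaces the carbonyl electrophile with a carbocation and restores the oxidation level afterwards.
- NaBH4 in MeOH reduces 9 to racemic tert-butyl 2-amino-4-{3-[(4,5-dibromo-1H-pyrrole-2-carbonyl)amino]-1-hydroxypropyl}-1H-imidazole-1-carboxylate F5.
- In MeSO3H at rt, F5 loses Boc and ionises to the imidazole-stabilised (diazafulvenium) cation, which closes onto pyrrole C3 to give (±)-hymenin F6.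
- Br2 in TFA gives (±)-5'-bromohymenin F7.
- Heating F7 in MeSO3H at 90 °C in a sealed tube causes tautomerisation and loss of HBr to give 12. The racemic centre is destroyed in this last operation.

Step 3 is the second risk.
- The guanidine can condense on the C4 ketone to give a 2-amino-5-bromopyrimidine.
- The aroyl group can transfer to the guanidine.
- NBS can attack pyrrole C3.
- The fallback sets out from 6 and comes back at 12. It uses a masked guanidine whose second nitrogen is a ring nitrogen, so the condensation on the C4 ketone that would lead to an aminopyrimidine is disfavoured.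
- 8 is now isolated (NBS, CH2Cl2) and heated with 2-aminopyrimidine and NaHCO3 in EtOH at 80 °C. This gives 4,5-dibromo-N-[3-(imidazo[1,2-a]pyrimidin-3-yl)-3-oxopropyl]-1H-pyrrole-2-carboxamide F3.
- MeSO3H at 70 °C cyclodehydrates F3 to 2,3-dibromo-4-(imidazo[1,2-a]pyrimidin-3-yl)-6,7-dihydropyrrolo[2,3-c]azepin-8(1H)-one F4.
- Hydrazine hydrate in EtOH at 100 °C degrades the pyrimidine ring of F4 and unmasks the 2-aminoimidazole of 12.

Step 2 is the third risk.
- Salt 4 can undergo methanolysis.
- The N–H acid chloride can lose HCl to an azafulvenone, which dimerises.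
- The acyl group can be over-reduced.
- The fallback sets out from 3 and comes back at 6. It separates the dearomatisation from the installation of the pyrrole acyl group.
- 3 is dearomatised with CbzCl/NaBH4 in MeOH at −78 °C, followed by aqueous HCl, to give benzyl 4-oxo-3,4-dihydropyridine-1(2H)-carboxylate F1.
- NaOMe in MeOH removes the carbamate to give 2,3-dihydropyridin-4(1H)-one F2.
- The lithium salt of F2 (LiHMDS 2.1 equiv, THF, −78 → 0 °C, the extra base covering the pyrrole N–H) is N-acylated with 2 to give 6.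

**Further compounds**
F1 | step 2 | benzyl 4-oxo-3,4-dihydropyridine-1(2H)-carboxylate | O=C1CCN(C=C1)C(=O)OCc1ccccc1
F2 | step 2 | 2,3-dihydropyridin-4(1H)-one | O=C1CCNC=C1
F3 | step 3 | 4,5-dibromo-N-[3-(imidazo[1,2-a]pyrimidin-3-yl)-3-oxopropyl]-1H-pyrrole-2-carboxamide | O=C(CCNC(=O)c1cc(Br)c(Br)[nH]1)c1cnc2ncccn12
F4 | step 3 | 2,3-dibromo-4-(imidazo[1,2-a]pyrimidin-3-yl)-6,7-dihydropyrrolo[2,3-c]azepin-8(1H)-one | O=C1NCC=C(c2cnc3ncccn23)c2c1[nH]c(Br)c2Br
F5 | step 4 | (±)-tert-butyl 2-amino-4-{3-[(4,5-dibromo-1H-pyrrole-2-carbonyl)amino]-1-hydroxypropyl}-1H-imidazole-1-carboxylate (racemic) | CC(C)(C)OC(=O)n1cc(nc1N)C(O)CCNC(=O)c1cc(Br)c(Br)[nH]1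
F6 | step 4 | (±)-hymenin (racemic) | Nc1nc(c[nH]1)C1CCNC(=O)c2[nH]c(Br)c(Br)c12
F7 | step 4 | (±)-5'-bromohymenin (racemic) | Nc1nc(c(Br)[nH]1)C1CCNC(=O)c2[nH]c(Br)c(Br)c12
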